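**Retrosynthetic overview**
- Target ⇒ both pyran rings closed in the last flask. Ring A: Knoevenagel/oxa-6π annulation of 2,4-dihydroxy-6-methoxyacetophenone onto a chiral α-branched enal that already holds the C3–CH(CH3)–aryl bond. Ring B: the same annulation of prenal onto the free phenol of that enal.
- Phenol-enal ⇒ (S)-3-arylbutanal + acetone ketal (Mukaiyama α-isopropylidenation, fluoride unmasking).
- (S)-3-Arylbutanal ⇒ β-aryl-β-methyl enal by iminium-catalysed transfer hydrogenation (sets the only stereocentre).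
- Enal ⇒ TIPS-protected 3,5-dimethoxyphenol: lithiation between the two OMe groups, addition to 4,4-dimethoxybutan-2-one.
- Ring order: both benzene rings are bought; pyran ring A, then pyran ring B, in one operation at the end.

Assumption: the stereocentre in the SMILES is read as (S) (CIP order: chromenyl aryl > chromene C3 > CH3 > H).

**Step 1**
Reactants: 1 3,5-dimethoxyphenol; 2 chlorotriisopropylsilane
Product: 3 (3,5-dimethoxyphenoxy)triisopropylsilane
Conditions: 2 (1.1 equiv), imidazole (2 equiv), DMF, rt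
Reagents that add atoms: chlorotriisopropylsilane (2), CC(C)[Si](Cl)(C(C)C)C(C)C
Why: Imidazole-promoted O-silylation; the bulky TIPS ether blocks metalation next to the phenol oxygen, so step 2 lithiates only between the two methoxy groups.

**Step 2**
Reactants: 3 (3,5-dimethoxyphenoxy)triisopropylsilane; 4 4,4-dimethoxybutan-2-one
Product: 7 (2E)-3-[2,6-dimethoxy-4-(triisopropylsilyloxy)phenyl]but-2-enal, via aryllithium 5 (not isolated), via acetal carbinol 6 (not isolated)
Conditions: n-BuLi, THF, 0 °C → rt; CeCl3, −78 °C; 4, −78 → 0 °C; then 2 M HCl, THF, rt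
Reagents that add atoms: 4,4-dimethoxybutan-2-one (4), CC(=O)CC(OC)OC; water, O
Why: Directed ortho-metalation between the two cooperating OMe groups gives one aryllithium, whose cerium-mediated 1,2-addition to the methyl ketone and acid-promoted dehydration/acetal hydrolysis give the β-methyl enal (no stereocentre remains; an E/Z mixture is acceptable for step 3).

**Step 3**
Reactants: 7 (2E)-3-[2,6-dimethoxy-4-(triisopropylsilyloxy)phenyl]but-2-enal
Product: 8 (3S)-3-[2,6-dimethoxy-4-(triisopropylsilyloxy)phenyl]butanal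
Conditions: (R)-2-tert-butyl-3-methylimidazolidin-4-one·CCl3CO2H (20 mol%), Hantzsch ester (diethyl 2,6-dimethyl-1,4-dihydropyridine-3,5-dicarboxylate, 1.2 equiv), CHCl3, −30 °C
Reagents that add atoms: none
Why: Iminium-catalysed organocatalytic transfer hydrogenation (MacMillan type): E/Z isomers equilibrate through the dienamine and hydride adds to one face of the β-carbon of the chiral iminium ion, setting the benzylic (S)-centre in the sense I recall for β-methylcinnamaldehyde with the (R)-catalyst (from memory; confirm on the first run).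

**Step 4**
Reactants: 8 (3S)-3-[2,6-dimethoxy-4-(triisopropylsilyloxy)phenyl]butanal; 9 2,2-dimethoxypropane
Product: 12 2-[(1R)-1-(4-hydroxy-2,6-dimethoxyphenyl)ethyl]-3-methylbut-2-enal, via enol silane 10 (not isolated), via methoxy aldehyde 11 (not isolated)
Conditions: Me3SiOTf (1.5 equiv), i-Pr2NEt (1.2 equiv), CH2Cl2, 0 °C; 9 (2 equiv), −78 → 0 °C; then Bu4NF, THF, rt
Reagents that add atoms: 2,2-dimethoxypropane (9), COC(C)(C)OC
Why: One-flask enol silane formation and Mukaiyama-type alkylation by the ketal-derived 2-methoxypropan-2-ylium ion builds the C3–CMe2 bond, then fluoride removes TIPS and eliminates methanol (E1cB) to the tetrasubstituted enal; the transient α-centre is destroyed and the benzylic centre is cross-conjugated, not acidic and untouched (its descriptor becomes R only because the CIP priorities change).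

**Step 5**
Reactants: 12 2-[(1R)-1-(4-hydroxy-2,6-dimethoxyphenyl)ethyl]-3-methylbut-2-enal; 13 1-(2,4-dihydroxy-6-methoxyphenyl)ethan-1-one; 14 3-methylbut-2-enal (prenal)
Product: 16 1-{3-[(1S)-1-(5,7-dimethoxy-2,2-dimethyl-2H-chromen-6-yl)ethyl]-5-hydroxy-7-methoxy-2,2-dimethyl-2H-chromen-6-yl}ethan-1-one (target), via hydroxyaryl chromene 15 (not isolated)
Conditions: 13 (1.2 equiv), ethylenediammonium diacetate (EDDA, 20 mol%), o-xylene, 140 °C; then 14 (2 equiv), 120 °C; one flask, one work-up
Reagents that add atoms: 1-(2,4-dihydroxy-6-methoxyphenyl)ethan-1-one (13), CC(=O)c1c(O)cc(O)cc1OC; 3-methylbut-2-enal (14), CC(C)=CC=O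
Why: Proposed new method: two amine-catalysed Knoevenagel/oxa-6π-electrocyclisation chromene annulations run back to back in one flask (closest known type: EDDA-catalysed phenol + enal chromenylation) — the iminium ion of the hindered enal is attacked by C3 of 13 (between its two OH groups), loss of amine gives a vinyl o-quinone methide that closes through the non-chelated 4-OH to ring A, then prenal does the same on the only remaining free phenol to close ring B, while the stereocentre is a spectator with no acidic or ionisable site and its descriptor changes from (R) to (S).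

**Compound list**
1 | 3,5-dimethoxyphenol | COc1cc(O)cc(OC)c1 | starting material
2 | chlorotriisopropylsilane | CC(C)[Si](Cl)(C(C)C)C(C)C | starting material
3 | (3,5-dimethoxyphenoxy)triisopropylsilane | COc1cc(OC)cc(O[Si](C(C)C)(C(C)C)C(C)C)c1 | intermediate
4 | 4,4-dimethoxybutan-2-one | CC(=O)CC(OC)OC | starting material
5 | [2,6-dimethoxy-4-(triisopropylsilyloxy)phenyl]lithium | [Li]c1c(OC)cc(O[Si](C(C)C)(C(C)C)C(C)C)cc1OC | intermediate
6 | 2-[2,6-dimethoxy-4-(triisopropylsilyloxy)phenyl]-4,4-dimethoxybutan-2-ol (racemic; formed as its alkoxide) | CC(O)(CC(OC)OC)c1c(OC)cc(O[Si](C(C)C)(C(C)C)C(C)C)cc1OC | intermediate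
7 | (2E)-3-[2,6-dimethoxy-4-(triisopropylsilyloxy)phenyl]but-2-enal | C/C(=C\C=O)c1c(OC)cc(O[Si](C(C)C)(C(C)C)C(C)C)cc1OC | intermediate
8 | (3S)-3-[2,6-dimethoxy-4-(triisopropylsilyloxy)phenyl]butanal | C[C@@H](CC=O)c1c(OC)cc(O[Si](C(C)C)(C(C)C)C(C)C)cc1OC | intermediate
9 | 2,2-dimethoxypropane | COC(C)(C)OC | starting material
10 | {[(3S)-3-[2,6-dimethoxy-4-(triisopropylsilyloxy)phenyl]but-1-en-1-yl]oxy}trimethylsilane (E/Z mixture) | C[C@@H](C=CO[Si](C)(C)C)c1c(OC)cc(O[Si](C(C)C)(C(C)C)C(C)C)cc1OC | intermediate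
11 | (3S)-3-[2,6-dimethoxy-4-(triisopropylsilyloxy)phenyl]-2-(2-methoxypropan-2-yl)butanal (C2 epimers) | C[C@@H](C(C=O)C(C)(C)OC)c1c(OC)cc(O[Si](C(C)C)(C(C)C)C(C)C)cc1OC | intermediate
12 | 2-[(1R)-1-(4-hydroxy-2,6-dimethoxyphenyl)ethyl]-3-methylbut-2-enal | C[C@@H](C(C=O)=C(C)C)c1c(OC)cc(O)cc1OC | intermediate
13 | 1-(2,4-dihydroxy-6-methoxyphenyl)ethan-1-one | CC(=O)c1c(O)cc(O)cc1OC | starting material
14 | 3-methylbut-2-enal | CC(C)=CC=O | starting material
15 | 1-{5-hydroxy-3-[(1S)-1-(4-hydroxy-2,6-dimethoxyphenyl)ethyl]-7-methoxy-2,2-dimethyl-2H-chromen-6-yl}ethan-1-one | COc1cc2c(c(O)c1C(C)=O)C=C([C@H](C)c1c(OC)cc(O)cc1OC)C(C)(C)O2 | intermediate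
16 | 1-{3-[(1S)-1-(5,7-dimethoxy-2,2-dimethyl-2H-chromen-6-yl)ethyl]-5-hydroxy-7-methoxy-2,2-dimethyl-2H-chromen-6-yl}ethan-1-one | COc1cc2c(c(O)c1C(C)=O)C=C([C@H](C)c1c(OC)cc3c(c1OC)C=CC(C)(C)O3)C(C)(C)O2 | target

**Totals**
Total steps: 5. Longest linear sequence: 5 (1 → 3 → 7 → 8 → 12 → 16).

**Steps most likely to fail, with fallbacks**

Step 5 is the main risk. The enal is tetrasubstituted and α-branched, so its condensation with 13 may be slow. 13 can also react at C5 or close through the chelated 2-OH, and the staged addition must keep prenal away from unreacted 13. The fallback sets out from 12. O-Alkylation with 3-chloro-3-methylbut-1-yne (K2CO3, KI, CuI, acetone, 50 °C) gives 2-[(1R)-1-{2,6-dimethoxy-4-[(2-methylbut-3-yn-2-yl)oxy]phenyl}ethyl]-3-methylbut-2-enal F1. F1 and 13 are then heated in a single charge (EDDA, o-xylene, 140 °C). Ring B now closes inside the molecule by aryl propargyl ether Claisen rearrangement, [1,5]-H shift and oxa-6π closure, while ring A closes by the condensation. No free prenal is present to consume 13. The fallback comes back to the route at 16.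

Step 3 is the second risk. The twisted 2,6-dimethoxyaryl group shields the β-carbon, so conversion or ee may be low, and the catalyst sense is assigned by analogy. The fallback sets out from 3 and takes the stereocentre from the chiral pool. Lithiation as in step 2 gives 5, and MgBr2·OEt2 converts it into [2,6-dimethoxy-4-(triisopropylsilyloxy)phenyl]magnesium bromide F2. With CuBr·SMe2 (10 mol%), F2 opens (R)-4-methyloxetan-2-one at the methyl-bearing carbon by SN2 with inversion (THF, −30 °C). This gives (3S)-3-[2,6-dimethoxy-4-(triisopropylsilyloxy)phenyl]butanoic acid F3. BH3·SMe2 reduces it to (3S)-3-[2,6-dimethoxy-4-(triisopropylsilyloxy)phenyl]butan-1-ol F4. Dess–Martin oxidation of F4 comes back to the route at 8, and compound 7 is bypassed.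

Step 4 is the third risk. The enol silane must attack a tertiary cation next to a crowded benzylic centre, and the aldehyde may self-condense. The fallback sets out from 8 and replaces the Lewis-acid alkylation by a directed aldol of a metalated imine with acetone itself. Cyclohexanamine and MgSO4 give (1E,3S)-N-cyclohexyl-3-[2,6-dimethoxy-4-(triisopropylsilyloxy)phenyl]butan-1-imine F5. LiN(i-Pr)2 (THF, −78 °C) and then acetone give the adduct (3S)-N-cyclohexyl-3-[2,6-dimethoxy-4-(triisopropylsilyloxy)phenyl]-2-(2-hydroxypropan-2-yl)butan-1-imine F6, which is not isolated. Aqueous oxalic acid hydrolyses and dehydrates it to 2-[(1R)-1-[2,6-dimethoxy-4-(triisopropylsilyloxy)phenyl]ethyl]-3-methylbut-2-enal F7. Bu4NF then removes the silyl group and comes back to the route at 12.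

**Further compounds**
F1 | step 5 | 2-[(1R)-1-{2,6-dimethoxy-4-[(2-methylbut-3-yn-2-yl)oxy]phenyl}ethyl]-3-methylbut-2-enal | C[C@@H](C(C=O)=C(C)C)c1c(OC)cc(OC(C)(C)C#C)cc1OC
F2 | step 3 | [2,6-dimethoxy-4-(triisopropylsilyloxy)phenyl]magnesium bromide | Br[Mg]c1c(OC)cc(O[Si](C(C)C)(C(C)C)C(C)C)cc1OC
F3 | step 3 | (3S)-3-[2,6-dimethoxy-4-(triisopropylsilyloxy)phenyl]butanoic acid | C[C@@H](CC(O)=O)c1c(OC)cc(O[Si](C(C)C)(C(C)C)C(C)C)cc1OC
F4 | step 3 | (3S)-3-[2,6-dimethoxy-4-(triisopropylsilyloxy)phenyl]butan-1-ol | C[C@@H](CCO)c1c(OC)cc(O[Si](C(C)C)(C(C)C)C(C)C)cc1OC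
F5 | step 4 | (1E,3S)-N-cyclohexyl-3-[2,6-dimethoxy-4-(triisopropylsilyloxy)phenyl]butan-1-imine | C[C@@H](C/C=N/C1CCCCC1)c1c(OC)cc(O[Si](C(C)C)(C(C)C)C(C)C)cc1OC
F6 | step 4 | (3S)-N-cyclohexyl-3-[2,6-dimethoxy-4-(triisopropylsilyloxy)phenyl]-2-(2-hydroxypropan-2-yl)butan-1-imine (C2 epimers) | C[C@@H](C(C=NC1CCCCC1)C(C)(C)O)c1c(OC)cc(O[Si](C(C)C)(C(C)C)C(C)C)cc1OC
F7 | step 4 | 2-[(1R)-1-[2,6-dimethoxy-4-(triisopropylsilyloxy)phenyl]ethyl]-3-methylbut-2-enal | C[C@@H](C(C=O)=C(C)C)c1c(OC)cc(O[Si](C(C)C)(C(C)C)C(C)C)cc1OC
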